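At any reading time a flask has a dose of Z behind it: its loading, as a fraction of L, times the hours, so a dose counts in hours. I held L at 48 mM and Q at 1.10 equiv, which makes L the limiting reagent. Alder at 4.00 h and maple at 6.00 h had both taken 0.720 h and read D 54% and 53%, within the scatter of 2 percentage points. So I put all the runs on this one clock.

common to all: L 48 mM
- cedar: Q 1.1 equiv; Z 9.7 mol%; run made earlier
- maple: Q 1.1 equiv; Z 12 mol%; run made earlier
- alder: Q 1.1 equiv; Z 18 mol%; run made earlier
- summer: Q 1.10 equiv; Z 10 mol%; time 12 h
- dawn: Q 1.10 equiv; Z 13 mol%; time 12 h
- midnight: Q 1.10 equiv; Z 17 mol%; time 12 h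

- cedar (time / h: L / %, D / %, X / %): 0.500: 80, 0, 18; 0.833: 71, 1, 22; 1.50: 55, 9, 41; 3.00: 32, 22, 42; 6.00: 18, 50, 36
- maple (time / h: L / %, D / %, X / %): 1.33: 50, 8, 36; 2.50: 34, 22, 40; 4.00: 22, 41, 41; 5.00: 20, 47, 36; 6.00: 14, 53, 34
- alder (time / h: L / %, D / %, X / %): 0.500: 72, 3, 28; 1.50: 34, 20, 43; 3.00: 19, 47, 31; 4.00: 12, 54, 30; 6.00: 8, 68, 22

(standard deviation of a reading: 2 percentage points)

- which of these there is most of at the end, counted by the L in it, summer (X / D / L)
- which of these there is most of at the end, counted by the L in it, dawn (X / D / L)
- which of these there is most of at the end, counted by the L in it, midnight (X / D / L)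
- how much there is at the end of the one of these that leads, in percent of the L charged: summer
- how much there is at the end of the one of these that leads, in percent of the L charged: dawn
- how much there is at the end of the one of these that leads, in percent of the L charged: midnight

On that clock the rungs came in order. By a dose of 0.145 h, cedar read L 55%. At 0.270 h, alder read X 43%, against L 34% and D 20%. At 0.582 h, cedar's D had reached 50%.

As read from the last two readings of each run, what was not yet D halved in a dose of 0.454 h in cedar, but needed 0.688 h in alder, at larger doses.

Alder's last reading, at a dose of 1.08 h, had D 68% against X 22%. The asked flasks take 1.20 h, 1.56 h and 2.04 h, so I expected D to lead in each.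

For the amounts, I first replaced the tail by one mean halving dose, alder's, which put midnight at 87.8%. But the halving dose read larger at the larger doses, so that figure for D was likely high. Stretching it once more by the same ratio gave my estimate of the halving dose past the readings, 1.04 h. From alder's last reading, that gave D 70.5% for summer, 76.7% for dawn and 83.1% for midnight, so at midnight the single mean stood 4.7 points above this estimate.

The forecast also had D leading, but lower than mine, at 68%, 75% and 81%, taking its falling constants to suggest that “the catalyst dies or is inhibited by product”.

In summer D led at 71.1%, and in dawn D led at 77.9%.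

    L + Z ⇌ Z + X (K = 4.10, k = 0.0250 M⁻¹ s⁻¹)
    Q + Z + X → Z + D (k = 0.330 M⁻² s⁻¹)

In summer, free Q fell from 56.1% of its charge at 6.00 h to 35.3% at 12.0 h, while Z stood at 100% of its charge. I then carried the halving dose from summer's end, where 28.9% of the L charged was not yet D, across the dose gap of 0.840 h to midnight. That left 16.5%, or D 83.5%, and in midnight D led at 83.5%.

(The earlier runs and the new flask were computed on assumed constants, and the scatter is random.)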